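## Retrosynthetic overview
1. Target ⇒ 13‑O‑silyl macrocycle. The silyl→acetate exchange comes last, because a 13‑acyloxy group is a leaving group towards base and Pd(0).
2. Ten‑membered ring and cis‑4,5‑oxirane ⇒ open‑chain iodomethyl enone bearing an isopropenyl carbinol. C2–C3 forms by a 10‑endo iodine‑atom‑transfer radical cyclisation, then O5 displaces the tertiary C4 iodide in the same flask.
3. C1–C10 ⇒ vinyl bromide + ethyl vinyl ether (Negishi, then NIS/H2O). C5–C6 ⇒ anti vinylogous Mukaiyama aldol of the butenolide with methacrolein.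
4. C8–C9 ⇒ catalytic asymmetric 2‑bromoallylation of a 4‑formylbutenolide with 2,3‑dibromopropene. O8 is acylated with methacryloyl chloride.
5. Butenolide ⇒ but‑2‑yne‑1,4‑diol + vinylMgCl + CO2. Ring order: butenolide, then carbocycle, then oxirane.

Assumption: the SMILES is read literally as (4S,5R,6R,8R) with C3 and C6 cis on the oxirane; germacrane numbering is used throughout (C1 ketone, C4/C5 oxirane, C6 lactone CH–O, C7=C11, C8 CH–O‑methacryloyl, C10=C14H2, C12 lactone C=O, C13 CH2O, C15 methyl).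

## Route

Step 1
Reactants: 1 but‑2‑yne‑1,4‑diol; 2 vinylmagnesium chloride; 3 carbon dioxide
Product: 5 3‑(hydroxymethyl)‑4‑vinylfuran‑2(5H)‑one, via magnesium chelate 4 (not isolated)
Conditions: 2 (4 equiv), CuI (10 mol %), THF–toluene, 80 °C, 16 h; CO2 (1 atm), −20 °C → rt; 2 M HCl
Reagents that add atoms: none
Why: Hydroxyl‑directed anti‑carbomagnesiation of the propargylic alkoxide puts vinyl on the carbon next to the chelating CH2O and Mg on the other carbon; carboxylation of that C–Mg bond places the acid cis to the chelating CH2OH so it lactonises on acidification; the symmetric diol leaves no regiochemical question and no stereocentre is formed.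

Step 2
Reactants: 5 3‑(hydroxymethyl)‑4‑vinylfuran‑2(5H)‑one
Product: 6 3‑[(tert‑butyldimethylsilyloxy)methyl]‑4‑vinylfuran‑2(5H)‑one
Conditions: TBSCl, imidazole, CH2Cl2, 0 °C → rt
Reagents that add atoms: tert‑butyldimethylsilyl chloride, CC(C)(C)[Si](C)(C)Cl
Why: Standard silylation of the primary alcohol; a silyl ether is used instead of the final acetate because an acyloxy group on C13 would be expelled from the C6 dienolate or silyloxyfuran (step 6), ionised by Pd(0) (step 7) and lost with carbonate (step 8).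

Step 3
Reactants: 6 3‑[(tert‑butyldimethylsilyloxy)methyl]‑4‑vinylfuran‑2(5H)‑one
Product: 8 4‑[(tert‑butyldimethylsilyloxy)methyl]‑5‑oxo‑2,5‑dihydrofuran‑3‑carbaldehyde, via secondary ozonide 7 (not isolated)
Conditions: O3, CH2Cl2, −78 °C (Sudan III end point); Me2S, −78 °C → rt
Reagents that add atoms: ozone, [O-][O+]=O (aldehyde oxygen)
Why: Criegee ozonolysis; electrophilic ozone cleaves the terminal monosubstituted C=C far faster than the tetrasubstituted, ester‑conjugated ring C=C, and the product carries no stereocentre.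

Step 4
Reactants: 8 4‑[(tert‑butyldimethylsilyloxy)methyl]‑5‑oxo‑2,5‑dihydrofuran‑3‑carbaldehyde; 9 2,3‑dibromoprop‑1‑ene
Product: 11 4‑[(1R)‑3‑bromo‑1‑hydroxybut‑3‑enyl]‑3‑[(tert‑butyldimethylsilyloxy)methyl]furan‑2(5H)‑one, via TMS ether 10 (not isolated)
Conditions: CrCl2 (10 mol %), chiral oxazoline–sulfonamide ligand (11 mol %), Et3N (20 mol %), Co phthalocyanine (1 mol %), Mn (2 equiv), TMSCl (1.5 equiv), LiCl, THF, rt; 1 M HCl–THF, 0 °C, 10 min
Reagents that add atoms: chlorotrimethylsilane, C[Si](C)(C)Cl (silicon is found only in 10, not in 11)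
Why: Catalytic asymmetric Nozaki–Hiyama 2‑haloallylation; Co(I) passes only the allylic bromide of 9 to Cr(II), the sp2 C–Br is inert without nickel, and the chiral sulfonamide on the allylchromium(III) selects the aldehyde face in a closed six‑membered transition state to set C8 as R, while TMSCl frees the Cr alkoxide as 10 and Mn regenerates Cr(II).

Step 5
Reactants: 11 4‑[(1R)‑3‑bromo‑1‑hydroxybut‑3‑enyl]‑3‑[(tert‑butyldimethylsilyloxy)methyl]furan‑2(5H)‑one; 12 methacryloyl chloride
Product: 13 (8R)‑methacrylate of 11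
Conditions: 12 (1.5 equiv), Et3N, DMAP (cat.), BHT (trace), CH2Cl2, −20 → 0 °C
Reagents that add atoms: none
Why: DMAP‑catalysed O‑acylation with retention at C8; translactonisation is impossible because C8 is trans to C12 across the tetrasubstituted C7=C11 bond, and C6 deprotonation cannot expel a group on C8 because C7 carries no charge in the dienolate.

Step 6
Reactants: 13 (8R)‑methacrylate of 11; 14 methacrolein
Product: 17 anti aldol (5S,6R,8R), via silyloxyfuran 15 (not isolated), via O‑TMS aldol 16 (not isolated)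
Conditions: TMSOTf (1.2 equiv), Et3N (1.5 equiv), Et2O, 0 °C, cannula‑filtered from Et3NH·OTf; 14 (3 equiv), cinchona thiourea–ammonium carboxylate salt (10 mol %, pseudoenantiomer giving 6R), CH2Cl2–Et2O, −30 °C; 1 M citric acid, MeOH, 0 °C
Reagents that add atoms: trimethylsilyl triflate, C[Si](C)(C)OS(=O)(=O)C(F)(F)F (silicon is found only in 15 and 16)
Why: Vinylogous Mukaiyama aldol reaction; soft enolisation aromatises the butenolide to 15, whose free C6 position attacks the hydrogen‑bond‑activated α‑branched enal in a 1,2 sense, and the chiral salt controls both faces in an open transition state to give the anti pair 5S,6R, with remote C8 untouched and the poor OTBS leaving group on C13 retained.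

Step 7
Reactants: 17 anti aldol (5S,6R,8R); 18 ethyl vinyl ether
Product: 22 iodomethyl enone (5S,6R,8R), via 1‑ethoxyvinyllithium 19 (not isolated), via 1‑ethoxyvinylzinc chloride 20 (not isolated), via 2‑ethoxydiene 21 (not isolated)
Conditions: 18, t‑BuLi, THF, −78 → 0 °C; ZnCl2; 17 (0.35 equiv), Pd(PPh3)4 (5 mol %), THF, rt → 40 °C; pad of basic alumina; NIS (1.1 equiv), NaHCO3, THF–H2O, 0 °C, dark
Reagents that add atoms: tert‑butyllithium, [Li]C(C)(C)C (lithium only in 19); zinc chloride, Cl[Zn]Cl (zinc only in 20); N‑iodosuccinimide, O=C1CCC(=O)N1I (iodine on C2); water, O (ketone oxygen on C1)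
Why: Negishi sp2–sp2 coupling of the 2‑bromo‑1‑alkene with an acetyl‑anion equivalent that tolerates esters and lactone (the free OH only consumes one extra equivalent), followed by electrophilic iodination of the enol‑ether CH2, by far the most nucleophilic alkene carbon, and hydrolysis of the α‑iodo oxocarbenium ion; this places iodine regiospecifically on C2 and touches no stereocentre.

Step 8
Reactants: 22 iodomethyl enone (5S,6R,8R)
Product: 24 13‑O‑TBS macrocyclic epoxide (4S,5R,6R,8R), via tertiary iodohydrin 23 (not isolated)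
Conditions: Mn2(CO)10 (10 mol %), powdered K2CO3 (3 equiv), degassed PhCF3–MeCN 4:1 (1 mM), blue LEDs, 25 °C
Reagents that add atoms: none
Why: Proposed new method: photogenerated •Mn(CO)5 abstracts iodine from 22 and the α‑keto radical at C2 adds to the CH2 terminus (C3) of the only electron‑rich alkene (10‑endo‑trig; with no H donor present and degenerate iodine exchange keeping radicals alive, a slow closure is tolerated), the tertiary C4 radical takes iodine from 22 or Mn(CO)5I to give 23, and carbonate lets O5 displace the iodide from the back with C5 retained; C4 is set under Curtin–Hammett control, because the two C4 iodides interconvert by iodine‑atom exchange under irradiation while the closure placing ring bonds C3 and C6 cis on the oxirane (Z‑cyclodecene‑like, less strained than the E‑like alternative) is expected to be faster; closest known reaction types are iodine‑atom‑transfer endo macrocyclisations of α‑iodo carbonyl compounds and iodine ATRA to allylic alcohols followed by base‑induced epoxide closure.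

Step 9
Reactants: 24 13‑O‑TBS macrocyclic epoxide (4S,5R,6R,8R); 25 acetic anhydride
Product: 27 target CNP0266914.1, via C13 alcohol 26 (not isolated)
Conditions: Et3N·3HF, MeCN, 0 °C → rt; then pyridine, 25, DMAP (cat.), 0 °C
Reagents that add atoms: none
Why: Near‑neutral fluoride cleavage of the primary Si–O bond leaves oxirane, enone and esters intact, and the only free hydroxyl is acetylated in the same flask under weakly basic conditions that do not deprotonate C6, so no stereocentre is touched.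

## Compound list
1 | but‑2‑yne‑1,4‑diol | OCC#CCO | starting material
2 | vinylmagnesium chloride | C=C[Mg]Cl | starting material
3 | carbon dioxide | O=C=O | starting material
4 | five‑membered alkenylmagnesium alkoxide chelate (Mg on C11 and on the C6 oxygen, vinyl on C7, CH2OMgCl on C11) | C=CC1=C(CO[Mg]Cl)[Mg]OC1 | intermediate
5 | 3‑(hydroxymethyl)‑4‑vinylfuran‑2(5H)‑one | O=C1OCC(C=C)=C1CO | intermediate
6 | 3‑[(tert‑butyldimethylsilyloxy)methyl]‑4‑vinylfuran‑2(5H)‑one | O=C1OCC(C=C)=C1CO[Si](C)(C)C(C)(C)C | intermediate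
7 | secondary ozonide: 4‑(1,2,4‑trioxolan‑3‑yl) analogue of 6 | O=C1OCC(C2OCOO2)=C1CO[Si](C)(C)C(C)(C)C | intermediate
8 | 4‑[(tert‑butyldimethylsilyloxy)methyl]‑5‑oxo‑2,5‑dihydrofuran‑3‑carbaldehyde | O=CC1=C(CO[Si](C)(C)C(C)(C)C)C(=O)OC1 | intermediate
9 | 2,3‑dibromoprop‑1‑ene | C=C(Br)CBr | starting material
10 | 4‑[(1R)‑3‑bromo‑1‑(trimethylsilyloxy)but‑3‑enyl]‑3‑[(tert‑butyldimethylsilyloxy)methyl]furan‑2(5H)‑one | C[Si](C)(C)O[C@H](CC(Br)=C)C1=C(CO[Si](C)(C)C(C)(C)C)C(=O)OC1 | intermediate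
11 | 4‑[(1R)‑3‑bromo‑1‑hydroxybut‑3‑enyl]‑3‑[(tert‑butyldimethylsilyloxy)methyl]furan‑2(5H)‑one (8R) | O[C@H](CC(Br)=C)C1=C(CO[Si](C)(C)C(C)(C)C)C(=O)OC1 | intermediate
12 | methacryloyl chloride | C=C(C)C(Cl)=O | starting material
13 | (1R)‑3‑bromo‑1‑{4‑[(tert‑butyldimethylsilyloxy)methyl]‑5‑oxo‑2,5‑dihydrofuran‑3‑yl}but‑3‑enyl 2‑methylprop‑2‑enoate | C=C(C)C(=O)O[C@H](CC(Br)=C)C1=C(CO[Si](C)(C)C(C)(C)C)C(=O)OC1 | intermediate
14 | methacrolein | C=C(C)C=O | starting material
15 | 2‑(trimethylsilyloxy)furan from 13 (C6–H free, CH2OTBS on C11, (8R) side chain on C7) | C=C(C)C(=O)O[C@H](CC(Br)=C)c1coc(O[Si](C)(C)C)c1CO[Si](C)(C)C(C)(C)C | intermediate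
16 | O5‑trimethylsilyl ether of 17 (5S,6R,8R) | C=C(C)C(=O)O[C@H](CC(Br)=C)C1=C(CO[Si](C)(C)C(C)(C)C)C(=O)O[C@H]1[C@@H](O[Si](C)(C)C)C(C)=C | intermediate
17 | (1R)‑3‑bromo‑1‑{(2R)‑4‑[(tert‑butyldimethylsilyloxy)methyl]‑2‑[(1S)‑1‑hydroxy‑2‑methylprop‑2‑enyl]‑5‑oxo‑2,5‑dihydrofuran‑3‑yl}but‑3‑enyl 2‑methylprop‑2‑enoate (O5/O6 anti) | C=C(C)C(=O)O[C@H](CC(Br)=C)C1=C(CO[Si](C)(C)C(C)(C)C)C(=O)O[C@H]1[C@@H](O)C(C)=C | intermediate
18 | ethyl vinyl ether | C=COCC | starting material
19 | 1‑ethoxyvinyllithium | [Li]C(=C)OCC | intermediate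
20 | 1‑ethoxyvinylzinc chloride | Cl[Zn]C(=C)OCC | intermediate
21 | 2‑ethoxy‑1,3‑diene: Br of 17 replaced by C(OEt)=CH2 (5S,6R,8R) | C=C(C)C(=O)O[C@H](CC(=C)C(=C)OCC)C1=C(CO[Si](C)(C)C(C)(C)C)C(=O)O[C@H]1[C@@H](O)C(C)=C | intermediate
22 | (1R)‑1‑{(2R)‑4‑[(tert‑butyldimethylsilyloxy)methyl]‑2‑[(1S)‑1‑hydroxy‑2‑methylprop‑2‑enyl]‑5‑oxo‑2,5‑dihydrofuran‑3‑yl}‑5‑iodo‑3‑methylidene‑4‑oxopentyl 2‑methylprop‑2‑enoate | C=C(C)C(=O)O[C@H](CC(=C)C(=O)CI)C1=C(CO[Si](C)(C)C(C)(C)C)C(=O)O[C@H]1[C@@H](O)C(C)=C | intermediate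
23 | (4R,5R,6R,8R)‑13‑(tert‑butyldimethylsilyloxy)‑5‑hydroxy‑4‑iodo‑8‑methacryloyloxy‑1‑oxogermacra‑7(11),10(14)‑dien‑6,12‑olide | C=C(C)C(=O)O[C@@H]1CC(=C)C(=O)CC[C@@](C)(I)[C@H](O)[C@@H]2OC(=O)C(CO[Si](C)(C)C(C)(C)C)=C21 | intermediate
24 | (4S,5R,6R,8R)‑13‑(tert‑butyldimethylsilyloxy)‑4,5‑epoxy‑8‑methacryloyloxy‑1‑oxogermacra‑7(11),10(14)‑dien‑6,12‑olide (C3/C6 cis on the oxirane) | C=C(C)C(=O)O[C@@H]1CC(=C)C(=O)CC[C@]2(C)O[C@@H]2[C@@H]2OC(=O)C(CO[Si](C)(C)C(C)(C)C)=C21 | intermediate
25 | acetic anhydride | CC(=O)OC(C)=O | starting material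
26 | 13‑hydroxy analogue of 24 (4S,5R,6R,8R) | C=C(C)C(=O)O[C@@H]1CC(=C)C(=O)CC[C@]2(C)O[C@@H]2[C@@H]2OC(=O)C(CO)=C21 | intermediate
27 | CNP0266914.1: (4S,5R,6R,8R)‑13‑acetoxy‑4,5‑epoxy‑8‑methacryloyloxy‑1‑oxogermacra‑7(11),10(14)‑dien‑6,12‑olide | C=C(C)C(=O)O[C@@H]1CC(=C)C(=O)CC[C@]2(C)O[C@@H]2[C@@H]2OC(=O)C(COC(C)=O)=C21 | target

## Step count and risks
Total steps: 9. Longest linear sequence: 9 (all fragments are purchased).

**Most likely to fail, 1: step 8.** The risks are:
- strain in the 10‑endo closure;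
- oligomerisation through the enone and methacrylate C=C bonds;
- transannular 6‑endo attack of the C4 radical on C14;
- loss of HI from 23;
- the cis/trans ratio at C4;
- C6 epimerisation or retro‑aldol cleavage by carbonate.

Fallback from 17 back to 24. The same C2–C3 bond is made by an intermolecular atom‑transfer radical addition, and the ring is closed by a polar C1–C10 coupling. Compound 17 and 2‑bromo‑N‑methoxy‑N‑methylacetamide (BrCC(=O)N(C)OC, 3 equiv; fac‑Ir(ppy)3, LiBr, DMF–H2O, blue LEDs) give the tertiary bromohydrin F1. K2CO3 in MeCN closes it to the epoxy Weinreb amide F2. Without ring strain to bias C4, the epimers are separated at this point. Cp2Zr(H)Cl in THF reduces the amide, not the esters, to the epoxy aldehyde F3. NiCl2 (1 %)/CrCl2 in DMSO at 2 mM joins the vinyl bromide carbon C10 to C1 and gives the macrocyclic C1 allylic alcohol F4 as both C1 epimers. Dess–Martin periodinane oxidises F4 to 24.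

**2: step 6.** The silyloxyfuran is hindered and 3,4‑disubstituted. Simultaneous anti and facial control with an enal is unproven on this substrate. Mukaiyama–Michael addition may compete.

Fallback from 15 back to 17. C5 is not controlled in the C–C bond formation and is corrected afterwards. A BINOL–Ti(IV) catalysed addition of 15 to 14, chosen only for its control of the C6 face, gives mainly the O‑TMS syn aldol F5. Citric acid then gives the syn aldol F6 (5R,6R,8R). Dess–Martin periodinane, buffered with NaHCO3 to spare the now acidic C6–H, gives the isopropenyl ketone F7. A reagent‑controlled Corey–Bakshi–Shibata reduction (Me‑CBS, catecholborane, −78 °C, catalyst enantiomer chosen for the matched case) delivers hydride to the face that gives 17.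

**3: step 4.** The aldehyde is very electron‑poor and may undergo pinacol coupling or reduction with Mn/Cr. The ee on this substrate class is unknown.

Fallback from 8 back to 11. C8 is set by ketone reduction instead of by C–C bond formation. An indium Barbier reaction of 8 with 9 (In, THF–H2O, rt) gives the racemic bromoallyl carbinol F8. Dess–Martin periodinane gives the bromoallyl ketone F9. (S)‑Me‑CBS/BH3·SMe2 at −40 °C, with the butenolide as the large group and CH2 as the small group, returns 11 as the R alcohol.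

## Further compounds
F1 | step 8 | tertiary bromohydrin (4R,5R,6R,8R): 17 with C4(CH3)(Br)–CH2CH2C(=O)N(OMe)Me in place of the isopropenyl group | C=C(C)C(=O)O[C@H](CC(Br)=C)C1=C(CO[Si](C)(C)C(C)(C)C)C(=O)O[C@H]1[C@@H](O)[C@](C)(Br)CCC(=O)N(C)OC
F2 | step 8 | epoxy Weinreb amide (4S,5R,6R,8R) | C=C(C)C(=O)O[C@H](CC(Br)=C)C1=C(CO[Si](C)(C)C(C)(C)C)C(=O)O[C@H]1[C@H]2O[C@@]2(C)CCC(=O)N(C)OC
F3 | step 8 | epoxy aldehyde (4S,5R,6R,8R) | C=C(C)C(=O)O[C@H](CC(Br)=C)C1=C(CO[Si](C)(C)C(C)(C)C)C(=O)O[C@H]1[C@H]2O[C@@]2(C)CCC=O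
F4 | step 8 | macrocyclic C1 allylic alcohol (1‑hydroxy analogue of 24, C1 epimers) | C=C(C)C(=O)O[C@@H]1CC(=C)C(O)CC[C@]2(C)O[C@@H]2[C@@H]2OC(=O)C(CO[Si](C)(C)C(C)(C)C)=C21
F5 | step 6 | O‑TMS syn aldol (5R,6R,8R) | C=C(C)C(=O)O[C@H](CC(Br)=C)C1=C(CO[Si](C)(C)C(C)(C)C)C(=O)O[C@H]1[C@H](O[Si](C)(C)C)C(C)=C
F6 | step 6 | syn aldol (5R,6R,8R), C5 epimer of 17 | C=C(C)C(=O)O[C@H](CC(Br)=C)C1=C(CO[Si](C)(C)C(C)(C)C)C(=O)O[C@H]1[C@H](O)C(C)=C
F7 | step 6 | isopropenyl ketone (C5 ketone, 6R,8R) | C=C(C)C(=O)O[C@H](CC(Br)=C)C1=C(CO[Si](C)(C)C(C)(C)C)C(=O)O[C@H]1C(=O)C(C)=C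
F8 | step 4 | racemic bromoallyl carbinol (rac‑11) | OC(CC(Br)=C)C1=C(CO[Si](C)(C)C(C)(C)C)C(=O)OC1
F9 | step 4 | bromoallyl ketone: 4‑(3‑bromobut‑3‑enoyl)‑3‑[(tert‑butyldimethylsilyloxy)methyl]furan‑2(5H)‑one | O=C(CC(Br)=C)C1=C(CO[Si](C)(C)C(C)(C)C)C(=O)OC1
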